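**Retrosynthetic overview**
- Target ⇐ cis-2,3-disubstituted 2,3-dihydrofuran: syn addition of H2 to the face opposite the two existing cis groups sets the last two ring centres (all-cis) and the same catalyst removes three benzyl groups.
- The oxolane is the only ring formed, late, in the biosynthetic bond order: first the 8–8′ C–C bond by one-electron oxidative coupling, then the C7–O–C7′ bond by attack of a benzylic hydroxyl on the partner benzylic carbon (here at the acyl level, through a p-alkoxyaryl oxocarbenium ion, the cationic counterpart of a quinone methide).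
- The 8–8′ coupling is made cross- and enantioselective as an organo-SOMO coupling of propanal with the silyl enol ether of 4′-benzyloxypropiophenone (sets ring C4); the C5 carbinol follows by Felkin addition of an aryl–titanium reagent that already carries the third C6C3 unit.
- The all-cis ring is pseudo-meso (its two halves differ only in the remote 8–3′ side chain), so the halves are kept chemically different (aldehyde versus ketone) until the ring centres are set.
- Third unit (R centre): Ir-catalysed asymmetric hydrogenation of an E-α-methylstilbene made from 5′-bromo-2′-hydroxyacetophenone and 4-benzyloxybenzyl chloride.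

Assumption: the target is taken exactly as the SMILES (all-cis oxolane 2S,3R,4S,5R; side-chain centre R); the facial senses of the two catalyst-controlled steps (3 and 5) are taken from the published models for the closest substrates, and both catalysts are available in either mirror form.

**Step 1**
Reactants: 1 1-(5-bromo-2-hydroxyphenyl)ethan-1-one
Product: 2 1-[2-(benzyloxy)-5-bromophenyl]ethan-1-one
Conditions: BnBr (1.1 equiv), K2CO3 (1.5 equiv), DMF, 60 °C
Reagents that add atoms: benzyl bromide, BrCc1ccccc1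
Why: Williamson ether synthesis on the phenoxide masks the phenol as a benzyl ether that survives the organometallic steps and is cleaved by the final hydrogenolysis; no stereocentre is formed.

**Step 2**
Reactants: 2 1-[2-(benzyloxy)-5-bromophenyl]ethan-1-one; 3 1-(benzyloxy)-4-(chloromethyl)benzene
Product: 6 1-(benzyloxy)-2-[(1E)-1-[4-(benzyloxy)phenyl]prop-1-en-2-yl]-4-bromobenzene, via benzylic Grignard reagent 4 (not isolated), via tertiary alcohol 5 (not isolated)
Conditions: 3, Mg, THF, 0 °C; then 2, −20 to 0 °C; 1 M HCl; crude 5, TsOH·H2O (5 mol%), toluene, 80 °C; recrystallisation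
Reagents that add atoms: none
Why: Grignard 1,2-addition to the aryl methyl ketone followed by acid-catalysed E1 dehydration under equilibrating conditions favours the conjugated trisubstituted E alkene (aryl groups trans), and the minor Z and 1,1-disubstituted isomers are removed by recrystallisation so that only one alkene geometry enters the hydrogenation.

**Step 3**
Reactants: 6 1-(benzyloxy)-2-[(1E)-1-[4-(benzyloxy)phenyl]prop-1-en-2-yl]-4-bromobenzene
Product: 7 1-(benzyloxy)-2-[(2R)-1-[4-(benzyloxy)phenyl]propan-2-yl]-4-bromobenzene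
Conditions: [Ir(cod)(L)][B(C6H3-3,5-(CF3)2)4] (1 mol%; L = (S)-4-tert-butyl-2-[2-(di-o-tolylphosphanyl)phenyl]-4,5-dihydro-1,3-oxazole), H2 (50 bar), CH2Cl2, 25 °C
Reagents that add atoms: none
Why: Iridium–phosphinooxazoline asymmetric hydrogenation of an unfunctionalised E-α-methylstilbene (Pfaltz type) adds H2 to one enantioface and sets the (R) benzylic centre in the sense known for (E)-1,2-diphenylpropene, while the aryl bromide and benzyl ethers are inert to this homogeneous catalyst.

**Step 4**
Reactants: 8 1-[4-(benzyloxy)phenyl]propan-1-one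
Product: 9 {[(1Z)-1-[4-(benzyloxy)phenyl]prop-1-en-1-yl]oxy}trimethylsilane
Conditions: Me3SiOTf (1.2 equiv), Et3N (1.5 equiv), CH2Cl2, 0 °C
Reagents that add atoms: trimethylsilyl trifluoromethanesulfonate, C[Si](C)(C)OS(=O)(=O)C(F)(F)F
Why: Soft enolisation with O-silylation gives the thermodynamically preferred Z silyl enol ether, the enol form of the second C3 unit needed for the oxidative coupling; no stereocentre is formed.

**Step 5**
Reactants: 9 {[(1Z)-1-[4-(benzyloxy)phenyl]prop-1-en-1-yl]oxy}trimethylsilane; 10 propanal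
Product: 11 (2S)-4-[4-(benzyloxy)phenyl]-2,3-dimethyl-4-oxobutanal (both C3 epimers)
Conditions: 10 (1 equiv), 9 (2 equiv), (2R,5R)-5-benzyl-2-tert-butyl-3-methylimidazolidin-4-one·CF3CO2H (20 mol%), (NH4)2Ce(NO3)6 (2.2 equiv), 2,6-di-tert-butylpyridine (2 equiv), H2O (2 equiv), acetone, −20 °C
Reagents that add atoms: none
Why: Proposed new method: the organo-SOMO α-enolation of aldehydes is extended to a β-methyl aryl enolsilane; the enamine of 10 is oxidised by one electron (tetravalent cerium) to a 3π-electron radical cation whose face anti to the benzyl and tert-butyl groups is attacked by the nucleophilic carbon of 9, and the resulting α-silyloxybenzyl radical is oxidised and desilylated to the ketone, so that C2 is set as S by the catalyst while C3 forms as a mixture that is erased in step 7; the closest known reaction is the MacMillan enantioselective α-enolation of aldehydes with 1-aryl enolsilanes and (NH4)2Ce(NO3)6, and the step is the laboratory counterpart of the one-electron 8–8′ coupling.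

**Step 6**
Reactants: 7 1-(benzyloxy)-2-[(2R)-1-[4-(benzyloxy)phenyl]propan-2-yl]-4-bromobenzene; 11 (2S)-4-[4-(benzyloxy)phenyl]-2,3-dimethyl-4-oxobutanal
Product: 14 (3S,4R)-4-{4-(benzyloxy)-3-[(2R)-1-[4-(benzyloxy)phenyl]propan-2-yl]phenyl}-1-[4-(benzyloxy)phenyl]-4-hydroxy-2,3-dimethylbutan-1-one (both C2 epimers; open form of its cyclic hemiketal), via aryllithium 12 (not isolated), via aryltitanium triisopropoxide 13 (not isolated)
Conditions: 7 (1.0 equiv), n-BuLi (1.05 equiv), THF, −78 °C; ClTi(O-i-Pr)3 (1.1 equiv), −78 to −40 °C; 11 (1.2 equiv), −78 to −20 °C; H2O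
Reagents that add atoms: none
Why: Bromine–lithium exchange and transmetalation give a non-basic aryltitanium reagent that adds only to the aldehyde (Reetz-type chemoselectivity, ketone untouched, no α-epimerisation) under Felkin–Anh control from the α-methyl centre, giving the 3,4-syn carbinol (4R); the minor anti epimer is carried on and removed after step 7 as a diastereomeric oxolane.

**Step 7**
Reactants: 14 (3S,4R)-4-{4-(benzyloxy)-3-[(2R)-1-[4-(benzyloxy)phenyl]propan-2-yl]phenyl}-1-[4-(benzyloxy)phenyl]-4-hydroxy-2,3-dimethylbutan-1-one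
Product: 17 4-[(2S,3R,4S,5R)-5-{4-hydroxy-3-[(2R)-1-(4-hydroxyphenyl)propan-2-yl]phenyl}-3,4-dimethyloxolan-2-yl]phenol (CNP0232576.2), via cyclic enol ether 15 (not isolated), via tribenzyl oxolane 16 (not isolated)
Conditions: PPTS (10 mol%), 4 Å MS, CH2Cl2, 25 °C; filtration through basic Al2O3; 10% Pd/C, H2 (4 atm), EtOAc, 25 °C; then EtOH added, H2 (4 atm), 25 °C
Reagents that add atoms: none
Why: Acid-catalysed hemiketalisation–dehydration (the benzylic hydroxyl attacks the aryl ketone and water leaves through the p-alkoxyaryl oxocarbenium ion) closes the ring without breaking the C–O bond at the carbinol centre and converges both C2 epimers of 14 on one enol ether, and heterogeneous syn-hydrogenation then delivers both hydrogens to the face opposite the cis methyl and aryl groups, setting ring C3 (R) and C2 (S) all-cis as in furan-to-all-cis-oxolane hydrogenations, before the same catalyst cleaves the three benzyl ethers.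

**Compound list**
1 | 1-(5-bromo-2-hydroxyphenyl)ethan-1-one | CC(=O)c1cc(Br)ccc1O | starting material
2 | 1-[2-(benzyloxy)-5-bromophenyl]ethan-1-one | CC(=O)c1cc(Br)ccc1OCc1ccccc1 | intermediate
3 | 1-(benzyloxy)-4-(chloromethyl)benzene | ClCc1ccc(OCc2ccccc2)cc1 | starting material
4 | [4-(benzyloxy)benzyl]magnesium chloride | Cl[Mg]Cc1ccc(OCc2ccccc2)cc1 | intermediate
5 | 2-[2-(benzyloxy)-5-bromophenyl]-1-[4-(benzyloxy)phenyl]propan-2-ol (racemic) | CC(O)(Cc1ccc(OCc2ccccc2)cc1)c1cc(Br)ccc1OCc1ccccc1 | intermediate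
6 | 1-(benzyloxy)-2-[(1E)-1-[4-(benzyloxy)phenyl]prop-1-en-2-yl]-4-bromobenzene | Brc1ccc(OCc2ccccc2)c(/C(C)=C/c2ccc(OCc3ccccc3)cc2)c1 | intermediate
7 | 1-(benzyloxy)-2-[(2R)-1-[4-(benzyloxy)phenyl]propan-2-yl]-4-bromobenzene | Brc1ccc(OCc2ccccc2)c([C@H](C)Cc2ccc(OCc3ccccc3)cc2)c1 | intermediate
8 | 1-[4-(benzyloxy)phenyl]propan-1-one | CCC(=O)c1ccc(OCc2ccccc2)cc1 | starting material
9 | {[(1Z)-1-[4-(benzyloxy)phenyl]prop-1-en-1-yl]oxy}trimethylsilane | C/C=C(\O[Si](C)(C)C)c1ccc(OCc2ccccc2)cc1 | intermediate
10 | propanal | CCC=O | starting material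
11 | (2S)-4-[4-(benzyloxy)phenyl]-2,3-dimethyl-4-oxobutanal (C3 epimers) | O=C[C@@H](C)C(C)C(=O)c1ccc(OCc2ccccc2)cc1 | intermediate
12 | {4-(benzyloxy)-3-[(2R)-1-[4-(benzyloxy)phenyl]propan-2-yl]phenyl}lithium | [Li]c1ccc(OCc2ccccc2)c([C@H](C)Cc2ccc(OCc3ccccc3)cc2)c1 | intermediate
13 | {4-(benzyloxy)-3-[(2R)-1-[4-(benzyloxy)phenyl]propan-2-yl]phenyl}tri(propan-2-yloxy)titanium | CC(C)O[Ti](OC(C)C)(OC(C)C)c1ccc(OCc2ccccc2)c([C@H](C)Cc2ccc(OCc3ccccc3)cc2)c1 | intermediate
14 | (3S,4R)-4-{4-(benzyloxy)-3-[(2R)-1-[4-(benzyloxy)phenyl]propan-2-yl]phenyl}-1-[4-(benzyloxy)phenyl]-4-hydroxy-2,3-dimethylbutan-1-one (C2 epimers) | O[C@@H](c1ccc(OCc2ccccc2)c([C@H](C)Cc2ccc(OCc3ccccc3)cc2)c1)[C@@H](C)C(C)C(=O)c1ccc(OCc2ccccc2)cc1 | intermediate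
15 | (2R,3S)-2-{4-(benzyloxy)-3-[(2R)-1-[4-(benzyloxy)phenyl]propan-2-yl]phenyl}-5-[4-(benzyloxy)phenyl]-3,4-dimethyl-2,3-dihydrofuran | CC1=C(c2ccc(OCc3ccccc3)cc2)O[C@@H](c2ccc(OCc3ccccc3)c([C@H](C)Cc3ccc(OCc4ccccc4)cc3)c2)[C@H]1C | intermediate
16 | (2S,3R,4S,5R)-2-[4-(benzyloxy)phenyl]-5-{4-(benzyloxy)-3-[(2R)-1-[4-(benzyloxy)phenyl]propan-2-yl]phenyl}-3,4-dimethyloxolane | C[C@@H]1[C@H](C)[C@H](c2ccc(OCc3ccccc3)c([C@H](C)Cc3ccc(OCc4ccccc4)cc3)c2)O[C@@H]1c1ccc(OCc2ccccc2)cc1 | intermediate
17 | 4-[(2S,3R,4S,5R)-5-{4-hydroxy-3-[(2R)-1-(4-hydroxyphenyl)propan-2-yl]phenyl}-3,4-dimethyloxolan-2-yl]phenol | C[C@@H]1[C@H](C)[C@H](c2ccc(O)c([C@H](C)Cc3ccc(O)cc3)c2)O[C@@H]1c1ccc(O)cc1 | target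

**Step count and risks**
Total steps: 7. Longest linear sequence: 5 (steps 1, 2, 3, 6, 7; the other branch is steps 4, 5, 6, 7).

Three steps most likely to fail:

Step 5. The bond joins two methyl-bearing carbons, the electron-rich enolsilane 9 can itself be oxidised, and yield or ee may be low. The fallback sets out from 8 and 10 and comes back at 11. Ketone 8 is brominated at the α-carbon (CuBr2, EtOAc–CHCl3, reflux) to 1-[4-(benzyloxy)phenyl]-2-bromopropan-1-one F1. Propanal 10 is condensed with (S)-1-amino-2-(methoxymethyl)pyrrolidine to (1E)-N-[(2S)-2-(methoxymethyl)pyrrolidin-1-yl]propan-1-imine F2. F2 is deprotonated with LiN(i-Pr)2 (THF, 0 °C) and alkylated with F1 at −100 °C (Enders hydrazone alkylation, attack anti to the methoxymethyl arm of the chelated azaenolate) to (3S,4E)-1-[4-(benzyloxy)phenyl]-4-{[(2S)-2-(methoxymethyl)pyrrolidin-1-yl]imino}-2,3-dimethylbutan-1-one F3. Two-phase cleavage of F3 with aqueous oxalic acid releases 11.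

Step 6. Substrate-controlled Felkin selectivity with an aryl nucleophile may be only moderate, and the aryltitanium may add slowly to the α,β-branched aldehyde. The fallback sets out from 7 and comes back at 14, replacing substrate control by reagent control. Aryllithium 12 (from 7 and n-BuLi) is trapped with B(O-i-Pr)3 and hydrolysed to {4-(benzyloxy)-3-[(2R)-1-[4-(benzyloxy)phenyl]propan-2-yl]phenyl}boronic acid F4. Boron–zinc exchange with Et2Zn (toluene, 60 °C) gives {4-(benzyloxy)-3-[(2R)-1-[4-(benzyloxy)phenyl]propan-2-yl]phenyl}(ethyl)zinc F5. F5 is added to 11 at −20 °C in the presence of 3-exo-morpholinoisoborneol (10 mol%, the enantiomer matched to the Felkin sense); arylzinc reagents do not touch the ketone, and the product is 14.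

Step 7. The benzylic C–O bond at the carbinol centre is acid-labile, the tetrasubstituted enol ether may saturate slowly on Pd/C, and ring C–O hydrogenolysis can compete once the phenols are free. The fallback sets out from 14 and comes back at 17, splitting the one-pot endgame into two orthogonal operations. The dehydration is run as before but 15 is isolated on Et3N-deactivated silica. It is saturated with the homogeneous cationic complex [Ir(cod)(PCy3)(py)]PF6 under H2 in CH2Cl2, which reduces tetrasubstituted alkenes from the open face and does not hydrogenolyse C–O bonds, to give isolated 16. The benzyl ethers are then removed separately by transfer hydrogenolysis (Pd(OH)2/C, cyclohexa-1,4-diene, EtOH) to give 17. This fallback makes no compound outside the list (none F0).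

**Further compounds**
F1 | step 5 | 1-[4-(benzyloxy)phenyl]-2-bromopropan-1-one (racemic) | CC(Br)C(=O)c1ccc(OCc2ccccc2)cc1
F2 | step 5 | (1E)-N-[(2S)-2-(methoxymethyl)pyrrolidin-1-yl]propan-1-imine | CC/C=N/N1CCC[C@H]1COC
F3 | step 5 | (3S,4E)-1-[4-(benzyloxy)phenyl]-4-{[(2S)-2-(methoxymethyl)pyrrolidin-1-yl]imino}-2,3-dimethylbutan-1-one (C2 epimers) | C[C@H](/C=N/N1CCC[C@H]1COC)C(C)C(=O)c1ccc(OCc2ccccc2)cc1
F4 | step 6 | {4-(benzyloxy)-3-[(2R)-1-[4-(benzyloxy)phenyl]propan-2-yl]phenyl}boronic acid | OB(O)c1ccc(OCc2ccccc2)c([C@H](C)Cc2ccc(OCc3ccccc3)cc2)c1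
F5 | step 6 | {4-(benzyloxy)-3-[(2R)-1-[4-(benzyloxy)phenyl]propan-2-yl]phenyl}(ethyl)zinc | CC[Zn]c1ccc(OCc2ccccc2)c([C@H](C)Cc2ccc(OCc3ccccc3)cc2)c1
F0 | step 7 | none | none
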